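## The problem

Phenylcandilide B, compound 12, is an achiral, fully aromatic benzofuran. Ring A (the furan) carries a CH2CO2Me arm at C2 and a methyl group at C3; ring B (the benzo ring) carries methoxy groups at C4 and C7 and a 4-hydroxyphenyl group (ring C) at C6, so C5–H is the only hydrogen on the bicycle. There is no stereocentre to set, so the difficulty is regiochemical: ring B is a pentasubstituted benzene whose five different substituents (C3a carbon, C4–OMe, C6 aryl, C7–OMe, C7a–O) must each be placed, and the furan must close with two different carbon substituents at C2 and C3. The groups that will not survive rough treatment are the free phenol of ring C (attacked by electrophilic oxidants), the hydroquinone dimethyl ether of ring B (oxidative demethylation to a quinone under one-electron oxidation) and the benzofuran-2-ylacetate (a saponifiable ester with an acidic methylene). The phenol should therefore travel masked, the acetate arm should arrive late under non-basic conditions, and radical-cation oxidants should be avoided. The feature that opens a short route is the pattern of ring B: the two methoxy groups are para to each other, and so are the C3a carbon substituent and the C6 aryl group, so ring B without O1 is a 2,5-disubstituted hydroquinone dimethyl ether available from a symmetrical 1,4-dihalide. In that ring C7a–H is the only hydrogen ortho to the C3a substituent, and C2 is at the carboxylic acid oxidation level once ring A is read as the enol form of a benzofuran-2(3H)-one. A 2-arylpropanoic acid at C3a thus already holds C3, its methyl group, C2 and O1, and its carboxylate can deliver O1 to C7a.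

## Retrosynthesis

**12 ⇐ 11 (O–benzyl).** The phenol of ring C cannot be free during a trivalent-iodine oxidation or a triflation, so 12 is traced to its benzyl ether 11. Benzyl is chosen over a silyl or acyl group because it arrives already installed in the commercial boronic acid 2 and tolerates strong amide base, brief acid and the oxidant. Its hydrogenolysis leaves the methyl ester, the methyl ethers and the tetrasubstituted furan double bond untouched.

**11 ⇐ 8 + 10 (C2–CH2).** Cutting the bond between C2 and the acetate methylene gives the benzofuran-2-yl triflate 8 and the zinc ester enolate 10, made in the flask from methyl bromoacetate 9. The acetate arm could instead be carried from the start, but that would pass a β-dicarbonyl-type chain through every earlier step. A one-step Wittig olefination of lactone 7 is shorter but is held in reserve, because an enolizable 3-substituted lactone may simply be deprotonated by the ylide. The forward step needs oxidative addition of an electron-rich heteroaryl triflate and a carbon nucleophile mild enough to leave the product ester and its acidic methylene alone; a Reformatsky-type zinc reagent meets that.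

**8 ⇐ 7 (C2–O sulfonate).** The triflate 8 is the O-sulfonylated enol of the lactone 7. This is the reason for choosing a lactone as the ring A precursor: its carbonyl carbon is C2 at the right oxidation level, C3 already bears the methyl group, and the enolate is an aromatic benzofuran-2-olate, so O-sulfonylation is favoured. The racemic C3 stereocentre of 7 disappears here.

**7 ⇐ 6 (O1–C7a, key disconnection).** Opening the lactone at the aryl–oxygen bond, not at the acyl–oxygen bond, gives the 2-arylpropanoic acid 6. The acyl–oxygen cut would require a phenol with three contiguous oxygen-bearing carbons and a regiochemical problem at every stage. The aryl–oxygen cut requires only a 1,2,4,5-tetrasubstituted benzene with one free position ortho to the side chain. The forward reaction is a carboxylate-directed palladation of that C–H bond followed by oxidation and C–O reductive elimination. It must occur on an electron-rich ring without one-electron oxidation and without decarboxylation of the arylacetic acid.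

**6 ⇐ 5 ⇐ 3 + 4 (C3a–C3).** The acid 6 comes from its tert-butyl ester 5, and 5 from the aryl bromide 3 and tert-butyl propanoate 4 by palladium-catalysed enolate α-arylation. This places the complete three-carbon unit (C3, methyl, C2) on the ring in one step; a two-step acetate arylation and methylation would be longer. The tert-butyl ester suppresses Claisen condensation and is removed by acid without touching the benzyl ether.

**3 ⇐ 1 + 2 (C6–C1′).** The biaryl bond is cut to the symmetrical 1,4-dibromo-2,5-dimethoxybenzene 1 and [4-(benzyloxy)phenyl]boronic acid 2. Because the two bromides of 1 are equivalent, the para relationship of aryl group and side chain is fixed by the starting material. The only requirement is to stop after one coupling, which an excess of the inexpensive dibromide secures.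

## Roads not taken

**Alternative 1:** Ring C is built instead of bought. The cut is through C3′–C4′ and C5′–C6′. The 6-(buta-1,3-dien-2-yl)benzofuran A1 would undergo a [4+2] cycloaddition, catalysed by CoBr2(dppe) with Zn and ZnI2, with ethynylboronic acid pinacol ester A2 to give the cyclohexa-1,4-dienyl boronate A3. Dehydrogenation and C–B oxidation would then reveal the phenol.
- Merits: the para regiochemistry of such cycloadditions of a 2-substituted diene like A1 with a terminal alkyne like A2 is dependable. The alkyne A2 is a commercial reagent, and the phenol is carried as a boronate, so no phenol protecting group is needed. In that one respect it is cleaner than the chosen plan.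
- Weak points: the key step builds a plain 4-hydroxyphenyl ring that is commercially available as a boronic acid, while the real difficulties (ring B substitution, O1–C7a, the C2/C3 pattern) all remain inside A1, which still has to be made. The dehydrogenation of A3 needs a quinone oxidant in the presence of an electron-rich dimethoxybenzofuran, and the boron oxidation must spare the methyl ester.
- Comparison: the chosen plan pays for its protecting group with one hydrogenolysis, but forms the biaryl bond in a single coupling and spends its key step on the bond that is hard to make.

**Alternative 2:** The cut is C6–C1′ together with C7–O, through an aryne spanning C6–C7. Lithium 2,2,6,6-tetramethylpiperidide would deprotonate (3-bromo-5-methoxyphenoxy)tri(propan-2-yl)silane A4 next to bromine. The resulting 3-silyloxyaryne would take up [4-(benzyloxy)phenyl]magnesium bromide A5 at the carbon remote from the silyloxy group, and the arylmagnesium so formed would be borylated and oxidized in the same flask to the biphenylol A6.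
- Merits: three contiguous ring B substituents are set in one operation, and the C7a oxygen is present from the start, so no C–H oxidation on an oxidation-prone ring is needed. That is a real advantage over the chosen plan, whose key step is exactly such an oxidation.
- Weak points: A4 has two hydrogens beside bromine, one flanked by the bulky silyloxy group and one by the methoxy group. Deprotonation at the less hindered, methoxy-flanked site would give the regioisomeric aryne and a product with the two oxygen substituents interchanged. The amide base can also add to the aryne in competition with the Grignard reagent A5. After A6 the route still needs O-methylation, desilylation and a furan annulation that places different groups at C2 and C3, so it is clearly longer.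
- Comparison: the chosen plan has regiochemical certainty (a symmetrical dibromide and a single available ortho C–H) and a seven-step count. Its fallback for the key step borrows the anionic oxygenation idea of this alternative.

**Alternative 3:** Ring B is formed from a four-membered ring; the bond formed is C3a–C4. Heating 3-[4-(benzyloxy)phenyl]-4-{5-[2-(tert-butyldimethylsilyloxy)ethyl]-4-methylfuran-2-yl}-4-hydroxycyclobut-2-en-1-one A7 would open it to a furyl vinylketene, which closes onto the furan β-carbon and tautomerizes to the 4,7-dihydroxybenzofuran A8.
- Merits: a reagent-free thermal step creates ring B with both oxygens and the C6 aryl group in place, and the union of a furan with a cyclobutenedione is convergent. As a construction of ring B it is more elegant than buying the ring.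
- Weak points: A7 requires a metallated trisubstituted furan and an aryl-substituted cyclobutenedione, each several steps from commercial materials, and their union must select one of two carbonyl groups. The hydroquinone A8 is air-sensitive and must be methylated at once. The C2 arm arrives as a protected alcohol and needs deprotection, two oxidations next to an electron-rich benzofuran, and esterification.
- Comparison: the chosen plan takes ring B with both methoxy groups from a catalogue compound, brings C2 in at the correct oxidation level, and reaches 12 in about half the number of steps.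

Key step: step 4

Remark on the chemistry: the α-stereocentre of 5, 6 and 7 is formed without control and is removed in step 5; these compounds are racemates, and their SMILES show one enantiomer (the same one throughout).

## Route

Step 1
Reactants: 1 1,4-dibromo-2,5-dimethoxybenzene; 2 [4-(benzyloxy)phenyl]boronic acid
Product: 3 4'-(benzyloxy)-4-bromo-2,5-dimethoxy-1,1'-biphenyl
Conditions: Pd(PPh3)4 (3 mol%), K2CO3 (2 M aq), toluene/EtOH, 80 °C; 1 in threefold excess
Reagents that add atoms: none
Why: Suzuki–Miyaura coupling; the two C–Br bonds of 1 are equivalent, so there is no regiochemical question, and the excess of 1 should make mono-coupling dominant, with unreacted 1 recovered.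

Step 2
Reactants: 3 4'-(benzyloxy)-4-bromo-2,5-dimethoxy-1,1'-biphenyl; 4 tert-butyl propanoate
Product: 5 tert-butyl (2RS)-2-{4-[4-(benzyloxy)phenyl]-2,5-dimethoxyphenyl}propanoate
Conditions: LiN(SiMe3)2 (2.3 equiv), Pd(dba)2 (2 mol%), P(tBu)3 (2 mol%), toluene, rt
Reagents that add atoms: none
Why: Palladium-catalysed α-arylation of a lithium ester enolate; the tert-butyl ester suppresses Claisen condensation and the excess base holds the product as its enolate, which prevents diarylation. The new stereocentre is formed racemic and is erased in step 5.

Step 3
Reactants: 5 tert-butyl (2RS)-2-{4-[4-(benzyloxy)phenyl]-2,5-dimethoxyphenyl}propanoate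
Product: 6 (2RS)-2-{4-[4-(benzyloxy)phenyl]-2,5-dimethoxyphenyl}propanoic acid
Conditions: CF3CO2H/CH2Cl2 (1:4), 0 °C to rt
Reagents that add atoms: none
Why: Acidolysis of the tert-butyl ester by loss of 2-methylpropene; the aryl benzyl ether and the methyl ethers should survive a short exposure to dilute acid.

Step 4
Reactants: 6 (2RS)-2-{4-[4-(benzyloxy)phenyl]-2,5-dimethoxyphenyl}propanoic acid
Product: 7 (3RS)-6-[4-(benzyloxy)phenyl]-4,7-dimethoxy-3-methyl-1-benzofuran-2(3H)-one
Conditions: Pd(OAc)2 (10 mol%), Ac-Gly-OH (30 mol%), PhI(OAc)2 (1.5 equiv), KOAc (1 equiv), t-BuOH, 80 °C
Reagents that add atoms: none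
Why: Carboxylate-directed C–H lactonization of the Pd(OAc)2/PhI(OAc)2 type, whose closest known form converts α,α-disubstituted arylacetic acids into benzofuran-2(3H)-ones. The potassium carboxylate of 6 binds divalent palladium, and the amino acid ligand assists concerted metalation–deprotonation of the one free ortho C–H (the future C7a), giving a six-membered palladacycle (Pd, O, C=O, Cα, C3a, C7a). PhI(OAc)2 oxidizes the palladacycle to tetravalent palladium, and C(sp2)–O reductive elimination with the bound carboxylate oxygen contracts it to the five-membered lactone ring and returns divalent palladium. Site selectivity rests on the substrate alone: the other ortho position carries the C4 methoxy group, C5–H is meta to the side chain, and ring C is beyond reach of the carboxylate. The electron-rich ring should speed the electrophilic palladation, and the α-methyl group gives a modest conformational bias toward closure. A two-electron palladium pathway is used so that the carboxylate is not oxidized to an acyloxy radical, which would decarboxylate to a stabilized benzylic radical. No stereocentre is created; the existing α-centre is racemic and is removed in step 5, so epimerization is without consequence. Any ortho-acetoxylated acid formed by competing C–OAc elimination would converge on 7 by acyl transfer.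

Step 5
Reactants: 7 (3RS)-6-[4-(benzyloxy)phenyl]-4,7-dimethoxy-3-methyl-1-benzofuran-2(3H)-one
Product: 8 6-[4-(benzyloxy)phenyl]-4,7-dimethoxy-3-methyl-1-benzofuran-2-yl trifluoromethanesulfonate
Conditions: Tf2O (1.2 equiv), iPr2NEt (1.5 equiv), CH2Cl2, −78 to 0 °C
Reagents that add atoms: trifluoromethanesulfonic anhydride, O=S(=O)(OS(=O)(=O)C(F)(F)F)C(F)(F)F
Why: Enol triflate formation; the C3–H of the aryl lactone is acidic enough for an amine base because the enolate is an aromatic benzofuran-2-olate, and O-sulfonylation of that enolate gives the heteroaryl triflate.

Step 6
Reactants: 8 6-[4-(benzyloxy)phenyl]-4,7-dimethoxy-3-methyl-1-benzofuran-2-yl trifluoromethanesulfonate; 9 methyl bromoacetate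
Product: 11 methyl 2-{6-[4-(benzyloxy)phenyl]-4,7-dimethoxy-3-methyl-1-benzofuran-2-yl}acetate, via bromo(2-methoxy-2-oxoethyl)zinc 10 (not isolated)
Conditions: 9, Zn dust, Me3SiCl (cat.), THF, 40 °C; then 8, Pd2(dba)3 (2.5 mol%), XPhos (10 mol%), THF, 50 °C
Reagents that add atoms: none
Why: Negishi cross-coupling of a Reformatsky reagent; zerovalent palladium inserts into the C–OTf bond, the zinc enolate transmetallates through carbon, and reductive elimination forms the C2–CH2 bond. The zinc reagent is too weakly basic to deprotonate or condense with the product ester.

Step 7
Reactants: 11 methyl 2-{6-[4-(benzyloxy)phenyl]-4,7-dimethoxy-3-methyl-1-benzofuran-2-yl}acetate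
Product: 12 methyl 2-[6-(4-hydroxyphenyl)-4,7-dimethoxy-3-methyl-1-benzofuran-2-yl]acetate (phenylcandilide B)
Conditions: H2 (1 atm), 10% Pd/C, EtOAc/MeOH, rt
Reagents that add atoms: none
Why: Hydrogenolysis of the aryl benzyl ether; the tetrasubstituted C2=C3 bond of the benzofuran, the methyl ester and the methyl ethers should be inert at ambient pressure and temperature.

## Compound list

1 | 1,4-dibromo-2,5-dimethoxybenzene | COc1cc(Br)c(OC)cc1Br | starting material
2 | [4-(benzyloxy)phenyl]boronic acid | OB(O)c1ccc(OCc2ccccc2)cc1 | starting material
3 | 4'-(benzyloxy)-4-bromo-2,5-dimethoxy-1,1'-biphenyl | COc1cc(-c2ccc(OCc3ccccc3)cc2)c(OC)cc1Br | intermediate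
4 | tert-butyl propanoate | CCC(=O)OC(C)(C)C | starting material
5 | tert-butyl (2RS)-2-{4-[4-(benzyloxy)phenyl]-2,5-dimethoxyphenyl}propanoate (racemic; one enantiomer drawn) | C[C@@H](C(=O)OC(C)(C)C)c1cc(OC)c(-c2ccc(OCc3ccccc3)cc2)cc1OC | intermediate
6 | (2RS)-2-{4-[4-(benzyloxy)phenyl]-2,5-dimethoxyphenyl}propanoic acid (racemic; one enantiomer drawn) | C[C@@H](C(=O)O)c1cc(OC)c(-c2ccc(OCc3ccccc3)cc2)cc1OC | intermediate
7 | (3RS)-6-[4-(benzyloxy)phenyl]-4,7-dimethoxy-3-methyl-1-benzofuran-2(3H)-one (racemic; one enantiomer drawn) | C[C@H]1C(=O)Oc2c(OC)c(-c3ccc(OCc4ccccc4)cc3)cc(OC)c21 | intermediate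
8 | 6-[4-(benzyloxy)phenyl]-4,7-dimethoxy-3-methyl-1-benzofuran-2-yl trifluoromethanesulfonate | Cc1c(OS(=O)(=O)C(F)(F)F)oc2c(OC)c(-c3ccc(OCc4ccccc4)cc3)cc(OC)c12 | intermediate
9 | methyl bromoacetate | COC(=O)CBr | starting material
10 | bromo(2-methoxy-2-oxoethyl)zinc | COC(=O)C[Zn]Br | intermediate
11 | methyl 2-{6-[4-(benzyloxy)phenyl]-4,7-dimethoxy-3-methyl-1-benzofuran-2-yl}acetate | COC(=O)Cc1oc2c(OC)c(-c3ccc(OCc4ccccc4)cc3)cc(OC)c2c1C | intermediate
12 | methyl 2-[6-(4-hydroxyphenyl)-4,7-dimethoxy-3-methyl-1-benzofuran-2-yl]acetate (phenylcandilide B) | COC(=O)Cc1oc2c(OC)c(-c3ccc(O)cc3)cc(OC)c2c1C | target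

## Step count and risks

Total: 7 steps. Longest linear sequence: 7 steps (from 1 to 12).

**Step 4 (key step).** Three processes may defeat it:
- slow palladation at a C–H flanked by the side chain and a methoxy group, in an acid lacking the gem-disubstitution of the best precedents;
- over-oxidation, either by enolization of the product lactone and α-oxidation at C3 by the trivalent-iodine reagent or by oxidative demethylation of ring B;
- decarboxylation, if a one-electron pathway intrudes.

The fallback introduces O1 by anionic chemistry instead of C–H oxidation; it sets out from 3 and returns at 7. One-flask deprotonation of 3 at the position between bromine and methoxy with in-situ borylation and oxidation (LiN(iPr)2 with B(OiPr)3 present, THF, −78 °C; then H2O2, NaOH) should give 4'-(benzyloxy)-4-bromo-2,5-dimethoxy-[1,1'-biphenyl]-3-ol F1. Protection (MOMCl, iPr2NEt, CH2Cl2) gives 4'-(benzyloxy)-4-bromo-2,5-dimethoxy-3-(methoxymethoxy)-1,1'-biphenyl F2. α-Arylation of 4 under the conditions of step 2 gives tert-butyl (2RS)-2-{4-[4-(benzyloxy)phenyl]-3,6-dimethoxy-2-(methoxymethoxy)phenyl}propanoate F3. Treatment with CF3CO2H in CH2Cl2 then cleaves the tert-butyl ester and the acetal, and the hydroxy acid closes to 7.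

**Step 6.** Transmetallation of the zinc enolate may be slower than loss of the triflate from the electron-rich heteroaryl palladium intermediate or than S–O cleavage of the triflate, which returns the lactone. The fallback sets out from 8 and returns at 11. Palladium-catalysed arylation of dimethyl malonate (Pd(OAc)2, P(tBu)3, K3PO4, toluene, 80 °C) should give dimethyl 2-{6-[4-(benzyloxy)phenyl]-4,7-dimethoxy-3-methyl-1-benzofuran-2-yl}propanedioate F4. Krapcho dealkoxycarbonylation (LiCl, wet DMSO, 140 °C) then leaves 11.

**Step 5.** The triflate is a ketene-acetal-type sulfonate on an electron-rich ring. It may hydrolyse during work-up or chromatography, and the lactone enolate may self-condense with unreacted lactone before it is sulfonylated. The fallback sets out from 7 and returns at 11, bypassing 8 and 10. Wittig olefination of the aryl lactone carbonyl with Ph3P=CHCO2Me in refluxing toluene, a reaction known to turn benzofuran-2(3H)-ones into benzofuran-2-ylacetates, should give 11 directly, because the olefination product aromatizes in the flask by a hydrogen shift from C3. No compound outside the route is made, hence the entry F0.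

**Step 1.** Statistical over-coupling to the terphenyl and a tedious separation from the excess dibromide may erode throughput. The fallback replaces statistics by halide chemoselectivity; it sets out from 1 and returns at 3. Mono bromine–lithium exchange (n-BuLi, 1 equiv, THF, −78 °C) and quenching with I2 should give 1-bromo-4-iodo-2,5-dimethoxybenzene F5. Its C–I bond should couple selectively with 2 (Pd(PPh3)4, K2CO3, toluene/EtOH, rt) to give 3.

## Further compounds

F1 | step 4 | 4'-(benzyloxy)-4-bromo-2,5-dimethoxy-[1,1'-biphenyl]-3-ol | COc1cc(-c2ccc(OCc3ccccc3)cc2)c(OC)c(O)c1Br
F2 | step 4 | 4'-(benzyloxy)-4-bromo-2,5-dimethoxy-3-(methoxymethoxy)-1,1'-biphenyl | COCOc1c(Br)c(OC)cc(-c2ccc(OCc3ccccc3)cc2)c1OC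
F3 | step 4 | tert-butyl (2RS)-2-{4-[4-(benzyloxy)phenyl]-3,6-dimethoxy-2-(methoxymethoxy)phenyl}propanoate (racemic; one enantiomer drawn) | C[C@@H](C(=O)OC(C)(C)C)c1c(OC)cc(-c2ccc(OCc3ccccc3)cc2)c(OC)c1OCOC
F4 | step 6 | dimethyl 2-{6-[4-(benzyloxy)phenyl]-4,7-dimethoxy-3-methyl-1-benzofuran-2-yl}propanedioate | COC(=O)C(C(=O)OC)c1oc2c(OC)c(-c3ccc(OCc4ccccc4)cc3)cc(OC)c2c1C
F0 | step 5 | none | none
F5 | step 1 | 1-bromo-4-iodo-2,5-dimethoxybenzene | COc1cc(I)c(OC)cc1Br
A1 | alternative 1 | methyl 2-[6-(buta-1,3-dien-2-yl)-4,7-dimethoxy-3-methyl-1-benzofuran-2-yl]acetate | COC(=O)Cc1oc2c(OC)c(C(=C)C=C)cc(OC)c2c1C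
A2 | alternative 1 | 2-ethynyl-4,4,5,5-tetramethyl-1,3,2-dioxaborolane | C#CB1OC(C)(C)C(C)(C)O1
A3 | alternative 1 | methyl 2-{4,7-dimethoxy-3-methyl-6-[4-(4,4,5,5-tetramethyl-1,3,2-dioxaborolan-2-yl)cyclohexa-1,4-dien-1-yl]-1-benzofuran-2-yl}acetate | COC(=O)Cc1oc2c(OC)c(C3=CCC(B4OC(C)(C)C(C)(C)O4)=CC3)cc(OC)c2c1C
A4 | alternative 2 | (3-bromo-5-methoxyphenoxy)tri(propan-2-yl)silane | COc1cc(Br)cc(O[Si](C(C)C)(C(C)C)C(C)C)c1
A5 | alternative 2 | [4-(benzyloxy)phenyl]magnesium bromide | Br[Mg]c1ccc(OCc2ccccc2)cc1
A6 | alternative 2 | 4'-(benzyloxy)-5-methoxy-3-{[tri(propan-2-yl)silyl]oxy}-[1,1'-biphenyl]-2-ol | COc1cc(O[Si](C(C)C)(C(C)C)C(C)C)c(O)c(-c2ccc(OCc3ccccc3)cc2)c1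
A7 | alternative 3 | 3-[4-(benzyloxy)phenyl]-4-{5-[2-(tert-butyldimethylsilyloxy)ethyl]-4-methylfuran-2-yl}-4-hydroxycyclobut-2-en-1-one (racemic) | O=C1C=C(c2ccc(OCc3ccccc3)cc2)C1(O)c1cc(C)c(CCO[Si](C)(C)C(C)(C)C)o1
A8 | alternative 3 | 6-[4-(benzyloxy)phenyl]-2-[2-(tert-butyldimethylsilyloxy)ethyl]-3-methyl-1-benzofuran-4,7-diol | Cc1c(CCO[Si](C)(C)C(C)(C)C)oc2c(O)c(-c3ccc(OCc4ccccc4)cc3)cc(O)c12
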